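**Strategy**

Ring numbering: C1 ketone, C2 (=CH), C3 (C–OMe), C4 (CHOH), C5/C6 epoxide carbons, C6 bearing farnesyl. The key step exploits the 1,3-placed oxygens at C1 and C3 of the six-membered ring: C2=C3 is read as methoxyacetylene and C1, C6, C5, C4 as a vinylketene, the ring as a latent 3-methoxyphenol. Irradiating a farnesyl-substituted α,β-unsaturated diazomethyl ketone triggers Wolff shift, ketene–ynol ether [2+2] cycloaddition, strain-releasing 4π opening and 6π closure: C1–C2 and C3–C4 form in one operation, regiospecifically, giving 2-farnesyl-5-methoxyphenol. Quinone formation, asymmetric nucleophilic epoxidation of C5=C6 and reduction of the C4 ketone anti to the epoxide then set the three stereocentres.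

Key step: step 6

Remarks on the chemistry:
- Farnesyl means (2E,6E)-3,7,11-trimethyldodeca-2,6,10-trien-1-yl throughout.
- Methoxyacetylene is assumed not to be reliably purchasable and is made in step 5.
- The sense of induction of the cinchona salt in step 8 cannot be predicted with confidence for this quinone. The choice between the two quasi-enantiomeric salts is not made in advance, and changes nothing else.
- But-3-yn-2-ol is used as the racemate; its stereocentre is removed in step 3.

**Route**

Step 1
Reactants: 1 (2E,6E)-farnesyl bromide; 2 but-3-yn-2-ol (racemic)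
Product: 3 (6E,10E)-7,11,15-trimethylhexadeca-6,10,14-trien-3-yn-2-ol (racemic)
Conditions: CuI (10 mol %), NaI (10 mol %), K2CO3, DMF, 20 °C
Reagents that add atoms: none
Why: the monovalent copper acetylide formed from 2 under carbonate base should displace the primary allylic bromide at its CH2 terminus (copper-catalysed alkyne allylation, SN2 sense), keeping the 2E alkene and giving the skipped enyne.

Step 2
Reactants: 3 (6E,10E)-7,11,15-trimethylhexadeca-6,10,14-trien-3-yn-2-ol
Product: 4 (3E,6E,10E)-7,11,15-trimethylhexadeca-3,6,10,14-tetraen-2-ol (racemic)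
Conditions: NaAlH2(OCH2CH2OCH3)2 (Red-Al), THF, 0 to 20 °C; aq. potassium sodium tartrate
Reagents that add atoms: none
Why: alkoxide-directed trans-hydroalumination of the propargylic alcohol followed by protonolysis should give only the E-allylic alcohol, the isolated trialkyl alkenes being inert to the aluminium hydride.

Step 3
Reactants: 4 (3E,6E,10E)-7,11,15-trimethylhexadeca-3,6,10,14-tetraen-2-ol
Product: 5 (3E,6E,10E)-7,11,15-trimethylhexadeca-3,6,10,14-tetraen-2-one
Conditions: MnO2 (activated, excess), CH2Cl2, 20 °C
Reagents that add atoms: none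
Why: MnO2 oxidation is selective for allylic alcohols and runs under neutral heterogeneous conditions, so the skipped dienone should not isomerise into conjugation.

Step 4
Reactants: 5 (3E,6E,10E)-7,11,15-trimethylhexadeca-3,6,10,14-tetraen-2-one
Product: 7 (3E,6E,10E)-1-diazo-7,11,15-trimethylhexadeca-3,6,10,14-tetraen-2-one, via trifluoroacetyl ketone 6 (not isolated)
Conditions: LiHMDS, THF, −78 °C, then CF3CO2CH2CF3; crude 6, MsN3, Et3N, H2O (1 equiv), MeCN, 20 °C
Reagents that add atoms: methanesulfonyl azide CS(=O)(=O)N=[N+]=[N-]; 2,2,2-trifluoroethyl trifluoroacetate O=C(OCC(F)(F)F)C(F)(F)F (its trifluoroacetyl group is carried only by 6)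
Why: detrifluoroacetylative diazo transfer, in which kinetic deprotonation at the α′-methyl group (not at the doubly allylic γ-CH2), Claisen trifluoroacetylation and Regitz diazo transfer with loss of the trifluoroacetyl group as the sulfonamide should give the unsaturated diazo ketone without the pyrazoline formation that plagues acyl chloride/diazomethane routes to enone diazo ketones.

Step 5
Reactants: 8 chloroacetaldehyde dimethyl acetal
Product: 10 methoxyacetylene, via sodium methoxyethynide 9 (not isolated)
Conditions: NaNH2 (3 equiv), liq. NH3, −33 °C; NH3 evaporated; aq. NaCl, −20 °C; distilled into ClCH2CH2Cl at −30 °C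
Reagents that add atoms: none
Why: successive amide-induced eliminations of methanol and HCl should give the sodium acetylide, which water protonates, and the volatile ynol ether is collected as a cold stock solution for immediate use.

Step 6
Reactants: 7 (3E,6E,10E)-1-diazo-7,11,15-trimethylhexadeca-3,6,10,14-tetraen-2-one; 10 methoxyacetylene
Product: 15 5-methoxy-2-[(2E,6E)-3,7,11-trimethyldodeca-2,6,10-trien-1-yl]phenol, via vinylketene 11 (not isolated), via vinylcyclobutenone 12 (not isolated), via dienylketene 13 (not isolated), via cyclohexadienone 14 (not isolated)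
Conditions: 10 (3 equiv), ClCH2CH2Cl, hν (254 nm, quartz, sealed tube), 20 °C; then 80 °C
Reagents that add atoms: none
Why: Light expels N2 from 7 and the alkenyl group shifts to the carbene carbon (photochemical Wolff rearrangement) to give vinylketene 11, whose ketene C=C adds to the ynol ether in a [2+2] cycloaddition (the four-membered ring closes by ketene–alkyne [2+2]), forming C1–C2 and C3–C4 of the later ring in cyclobutenone 12. Heating then drives the strain-releasing 4π electrocyclic opening of 12 to dienylketene 13, whose thermal disrotatory 6π electrocyclisation closes the six-membered ring (C1–C6) to dienone 14, which tautomerises to phenol 15. The closest known reaction type is the Danheiser benzannulation in its second-generation diazo ketone variant with alkoxy- and siloxyalkynes. No stereocentre is set, since the sp3 centres of 12 and 14 are transient and are erased on aromatisation. The step needs regioselectivity, secured by polarisation: the nucleophilic CH terminus of methoxyacetylene attacks the electrophilic ketene carbon, so OMe ends meta to OH and farnesyl ortho to it. It also needs chemoselectivity of the ketene for the ynol ether over the three trialkyl alkenes of the chain, secured by the much higher ketenophilicity of ynol ethers and their use in excess.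

Step 7
Reactants: 15 5-methoxy-2-[(2E,6E)-3,7,11-trimethyldodeca-2,6,10-trien-1-yl]phenol
Product: 16 2-methoxy-5-[(2E,6E)-3,7,11-trimethyldodeca-2,6,10-trien-1-yl]cyclohexa-2,5-diene-1,4-dione
Conditions: (KSO3)2NO (2.5 equiv), KH2PO4, Aliquat 336 (cat.), CH2Cl2/H2O, 20 °C
Reagents that add atoms: Fremy's salt (potassium nitrosodisulfonate) [K+].[K+].[O]N(S(=O)(=O)[O-])S(=O)(=O)[O-]
Why: Teuber oxidation, in which the nitroxide abstracts the phenolic hydrogen and a second equivalent adds at the free para position (C4, activated by the ortho methoxy group), should give the para-quinone after loss of imidodisulfonate, the isolated alkenes being inert to the radical.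

Step 8
Reactants: 16 2-methoxy-5-[(2E,6E)-3,7,11-trimethyldodeca-2,6,10-trien-1-yl]cyclohexa-2,5-diene-1,4-dione
Product: 17 (5S,6R)-5,6-epoxy-3-methoxy-6-[(2E,6E)-3,7,11-trimethyldodeca-2,6,10-trien-1-yl]cyclohex-2-ene-1,4-dione
Conditions: t-BuOOH, N-benzylcinchoninium or N-benzylcinchonidinium chloride (10 mol %, the quasi-enantiomer that delivers 5S,6R), aq. NaOH, toluene, 0 °C
Reagents that add atoms: tert-butyl hydroperoxide CC(C)(C)OO
Why: Weitz–Scheffer nucleophilic epoxidation under asymmetric phase-transfer catalysis, in which the peroxide anion ion-paired with the chiral ammonium should add only to the farnesyl-bearing C5=C6 bond (C2=C3 is a deactivated vinylogous ester) and close to the necessarily cis-fused epoxide, the face chosen by the ion pair setting C5 and C6 together, as known for 2-alkyl-1,4-naphthoquinones.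

Step 9
Reactants: 17 (5S,6R)-5,6-epoxy-3-methoxy-6-[(2E,6E)-3,7,11-trimethyldodeca-2,6,10-trien-1-yl]cyclohex-2-ene-1,4-dione
Product: 18 (4S,5R,6R)-5,6-epoxy-4-hydroxy-3-methoxy-6-[(2E,6E)-3,7,11-trimethyldodeca-2,6,10-trien-1-yl]cyclohex-2-en-1-one (yanuthone X2)
Conditions: NaBH4 (0.5 equiv), CeCl3·7H2O, MeOH, −78 °C
Reagents that add atoms: none
Why: Luche 1,2-reduction should take the C4 ketone (C1 is a vinylogous ester carbonyl next to the quaternary C6) and deliver hydride to the face anti to the epoxide oxygen (polar Felkin–Anh-type substrate control), setting C4 as S with the hydroxyl cis to the epoxide.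

**Compound list**

1 | (2E,6E)-farnesyl bromide, (2E,6E)-1-bromo-3,7,11-trimethyldodeca-2,6,10-triene | BrC/C=C(\C)CC/C=C(\C)CCC=C(C)C | starting material
2 | but-3-yn-2-ol (racemic) | CC(O)C#C | starting material
3 | (6E,10E)-7,11,15-trimethylhexadeca-6,10,14-trien-3-yn-2-ol (racemic) | CC(O)C#CC/C=C(\C)CC/C=C(\C)CCC=C(C)C | intermediate
4 | (3E,6E,10E)-7,11,15-trimethylhexadeca-3,6,10,14-tetraen-2-ol (racemic) | CC(O)/C=C/C/C=C(\C)CC/C=C(\C)CCC=C(C)C | intermediate
5 | (3E,6E,10E)-7,11,15-trimethylhexadeca-3,6,10,14-tetraen-2-one | CC(=O)/C=C/C/C=C(\C)CC/C=C(\C)CCC=C(C)C | intermediate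
6 | trifluoroacetyl ketone, (5E,8E,12E)-1,1,1-trifluoro-9,13,17-trimethyloctadeca-5,8,12,16-tetraene-2,4-dione (carried on crude) | FC(F)(F)C(=O)CC(=O)/C=C/C/C=C(\C)CC/C=C(\C)CCC=C(C)C | intermediate
7 | (3E,6E,10E)-1-diazo-7,11,15-trimethylhexadeca-3,6,10,14-tetraen-2-one | [N-]=[N+]=CC(=O)/C=C/C/C=C(\C)CC/C=C(\C)CCC=C(C)C | intermediate
8 | chloroacetaldehyde dimethyl acetal (2-chloro-1,1-dimethoxyethane) | COC(CCl)OC | starting material
9 | sodium methoxyethynide | [Na+].[C-]#COC | intermediate
10 | methoxyacetylene (methoxyethyne) | COC#C | intermediate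
11 | vinylketene, (3E,6E,10E)-7,11,15-trimethylhexadeca-1,3,6,10,14-pentaen-1-one | O=C=C/C=C/C/C=C(\C)CC/C=C(\C)CCC=C(C)C | intermediate
12 | vinylcyclobutenone, 3-methoxy-4-[(1E,4E,8E)-5,9,13-trimethyltetradeca-1,4,8,12-tetraen-1-yl]cyclobut-2-en-1-one (racemic) | COC1=CC(=O)C1/C=C/C/C=C(\C)CC/C=C(\C)CCC=C(C)C | intermediate
13 | dienylketene, (3E,5E,8E,12E)-3-methoxy-9,13,17-trimethyloctadeca-1,3,5,8,12,16-hexaen-1-one | O=C=C\C(OC)=C/C=C/C/C=C(\C)CC/C=C(\C)CCC=C(C)C | intermediate
14 | cyclohexadienone, 3-methoxy-6-[(2E,6E)-3,7,11-trimethyldodeca-2,6,10-trien-1-yl]cyclohexa-2,4-dien-1-one (racemic) | COC1=CC(=O)C(C/C=C(\C)CC/C=C(\C)CCC=C(C)C)C=C1 | intermediate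
15 | 5-methoxy-2-[(2E,6E)-3,7,11-trimethyldodeca-2,6,10-trien-1-yl]phenol | COc1ccc(C/C=C(\C)CC/C=C(\C)CCC=C(C)C)c(O)c1 | intermediate
16 | 2-methoxy-5-[(2E,6E)-3,7,11-trimethyldodeca-2,6,10-trien-1-yl]cyclohexa-2,5-diene-1,4-dione | COC1=CC(=O)C(C/C=C(\C)CC/C=C(\C)CCC=C(C)C)=CC1=O | intermediate
17 | (5S,6R)-5,6-epoxy-3-methoxy-6-[(2E,6E)-3,7,11-trimethyldodeca-2,6,10-trien-1-yl]cyclohex-2-ene-1,4-dione, equal to (1R,6S)-4-methoxy-1-farnesyl-7-oxabicyclo[4.1.0]hept-3-ene-2,5-dione | COC1=CC(=O)[C@]2(C/C=C(\C)CC/C=C(\C)CCC=C(C)C)O[C@@H]2C1=O | intermediate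
18 | yanuthone X2, (4S,5R,6R)-5,6-epoxy-4-hydroxy-3-methoxy-6-[(2E,6E)-3,7,11-trimethyldodeca-2,6,10-trien-1-yl]cyclohex-2-en-1-one, equal to (1R,5S,6R)-5-hydroxy-4-methoxy-1-farnesyl-7-oxabicyclo[4.1.0]hept-3-en-2-one | COC1=CC(=O)[C@]2(C/C=C(\C)CC/C=C(\C)CCC=C(C)C)O[C@@H]2[C@@H]1O | target

**Step count and risks**

Total step count: 9. Longest linear sequence: 8 steps (steps 1 to 4 and 6 to 9); step 5 is a one-step side branch.

Steps most likely to fail:

The key annulation, step 6. Under 254 nm light the polyene may drift into E/Z isomerisation of the enone and sensitised reactions of the skipped diene, ketene 11 may oligomerise before it is trapped, the volatile ynol ether may be lost, and phenol 15 may be O-acylated by 11 (a brief K2CO3/MeOH treatment would cleave such esters). The fallback sets out from 7 and comes back at 15, and makes the ketene thermally instead of photochemically. In the dark, PhCO2Ag (10 mol %) with Et3N in aqueous THF should effect the Wolff rearrangement with capture by water to give (3E,6E,10E)-7,11,15-trimethylhexadeca-3,6,10,14-tetraenoic acid F1. (COCl)2 with catalytic DMF in CH2Cl2 at 0 °C should convert it into (3E,6E,10E)-7,11,15-trimethylhexadeca-3,6,10,14-tetraenoyl chloride F2. Slow addition of Et3N to F2 and excess 10 in toluene at 0 to 20 °C should generate 11 by dehydrochlorination and trap it as 12 (the classical acid chloride/amine/alkoxyacetylene cyclobutenone synthesis); heating the filtered solution to 80–110 °C should complete the 4π/6π sequence to 15. The two ring bonds are still made in one operation.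

The asymmetric epoxidation, step 8. Facial discrimination within the ammonium–peroxide ion pair may be weak, giving low enantiomeric excess, and hydroxide may attack the methoxyquinone or trigger tautomerisation of the farnesylquinone towards a chromenol. The fallback sets out from 16 and comes back at 18, and replaces asymmetric catalysis by an enzymatic kinetic resolution. Achiral Weitz–Scheffer epoxidation (H2O2, Na2CO3, THF/H2O, 0 °C) should give the racemic epoxyquinone rac-17 F3. Luche reduction as in step 9 should give the racemic cis-epoxy alcohol rac-18 F4. Lipase-catalysed transesterification (Burkholderia cepacia lipase or Candida antarctica lipase B, vinyl acetate, t-BuOMe, 30 °C), with the lipase chosen so that the unwanted enantiomer is acylated and run past half conversion, should convert it into the acetate of ent-18 F5 and leave 18, which is separated by chromatography. Scalemic material from step 8 could be polished in the same way.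

The reduction, step 9. Hydride may be delivered from the epoxide face through metal coordination to the epoxide oxygen, giving the trans alcohol, or the two faces may be poorly discriminated. The fallback sets out from 17 and comes back at 18, and deliberately makes the epimer and inverts it. i-Bu2AlH in THF at −78 °C, which coordinates the epoxide oxygen and delivers hydride syn to it, should give the trans-epoxy alcohol (4R,5R,6R)-5,6-epoxy-4-hydroxy-3-methoxy-6-farnesylcyclohex-2-en-1-one F6. Mitsunobu inversion (4-nitrobenzoic acid, PPh3, diisopropyl azodicarboxylate, THF, 0 °C) should give the 4-nitrobenzoate of 18 F7. Methanolysis (K2CO3, MeOH, 0 °C) should release 18.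

Further compounds
F1 | step 6 | (3E,6E,10E)-7,11,15-trimethylhexadeca-3,6,10,14-tetraenoic acid | OC(=O)C/C=C/C/C=C(\C)CC/C=C(\C)CCC=C(C)C
F2 | step 6 | (3E,6E,10E)-7,11,15-trimethylhexadeca-3,6,10,14-tetraenoyl chloride | ClC(=O)C/C=C/C/C=C(\C)CC/C=C(\C)CCC=C(C)C
F3 | step 8 | rac-17, racemic 5,6-epoxy-3-methoxy-6-farnesylcyclohex-2-ene-1,4-dione (both enantiomers written) | COC1=CC(=O)[C@]2(C/C=C(\C)CC/C=C(\C)CCC=C(C)C)O[C@@H]2C1=O.COC1=CC(=O)[C@@]2(C/C=C(\C)CC/C=C(\C)CCC=C(C)C)O[C@H]2C1=O
F4 | step 8 | rac-18, racemic cis-5,6-epoxy-4-hydroxy-3-methoxy-6-farnesylcyclohex-2-en-1-one (both enantiomers written) | COC1=CC(=O)[C@]2(C/C=C(\C)CC/C=C(\C)CCC=C(C)C)O[C@@H]2[C@@H]1O.COC1=CC(=O)[C@@]2(C/C=C(\C)CC/C=C(\C)CCC=C(C)C)O[C@H]2[C@H]1O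
F5 | step 8 | acetate of ent-18, (4R,5S,6S)-5,6-epoxy-3-methoxy-1-oxo-6-farnesylcyclohex-2-en-4-yl acetate | COC1=CC(=O)[C@@]2(C/C=C(\C)CC/C=C(\C)CCC=C(C)C)O[C@H]2[C@H]1OC(C)=O
F6 | step 9 | (4R,5R,6R)-5,6-epoxy-4-hydroxy-3-methoxy-6-farnesylcyclohex-2-en-1-one (C4 epimer of 18) | COC1=CC(=O)[C@]2(C/C=C(\C)CC/C=C(\C)CCC=C(C)C)O[C@@H]2[C@H]1O
F7 | step 9 | 4-nitrobenzoate of 18, (4S,5R,6R)-5,6-epoxy-3-methoxy-1-oxo-6-farnesylcyclohex-2-en-4-yl 4-nitrobenzoate | COC1=CC(=O)[C@]2(C/C=C(\C)CC/C=C(\C)CCC=C(C)C)O[C@@H]2[C@@H]1OC(=O)c1ccc(cc1)[N+](=O)[O-]
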